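## Retrosynthetic overview

1. Last bond, C5–C1′: the tetronic acid is carried as an aromatic 2,4-bis(silyloxy)-3-methylfuran. A palladium-catalysed asymmetric allylation with the allylic tert-butyl carbonate of the complete side chain destroys the furan aromaticity, returns the lactone and sets C5 (R).
2. C8′=C9′ (E): Julia–Kocienski olefination of a geranyl-derived (E)-enal with a tetrazolyl sulfone that already carries C10′ (S) and the 3-furyl ring.
3. Enal: from geranyl acetate (both trisubstituted E-alkenes are bought) by terminal SeO2 oxidation, carbonate formation, deacetylation and MnO2 oxidation.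
4. Sulfone: Evans allylation sets C10′; Mitsunobu thioether and oxidation; B-alkyl Suzuki coupling with 3-bromofuran.
5. Rings: none is built. The 3-furyl ring is attached intact first; the lactone ring is bought as 3-methyltetronic acid, made aromatic as the silyloxyfuran, and de-aromatised again in the last step.

Assumption: step 12 is written for the enantiomer of the ligand that gives 5R (assigned by the first run); 3-methyltetronic acid is taken as a catalogue compound.

## Route

Step 1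
Reactants: 1 geranyl acetate [(2E)-3,7-dimethylocta-2,6-dien-1-yl acetate]
Product: 2 (2E,6E)-8-hydroxy-3,7-dimethylocta-2,6-dien-1-yl acetate
Conditions: SeO2 (0.4 equiv), t-BuOOH (70% aq., 3 equiv), salicylic acid (0.1 equiv), CH2Cl2, 23 °C
Reagents that add atoms: selenium dioxide, O=[Se]=O (oxygen carrier); tert-butyl hydroperoxide, CC(C)(C)OO (terminal oxidant that reloads it)
Why: Riley–Sharpless allylic oxidation (ene reaction then [2,3] shift) hydroxylates the E-methyl of the electron-richer distal alkene and leaves the acetate-deactivated 2,3-alkene alone, giving the (6E)-allylic alcohol.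

Step 2
Reactants: 2 (2E,6E)-8-hydroxy-3,7-dimethylocta-2,6-dien-1-yl acetate
Product: 3 (2E,6E)-8-[(tert-butoxycarbonyl)oxy]-3,7-dimethylocta-2,6-dien-1-yl acetate
Conditions: Boc2O (1.3 equiv), DMAP (0.1 equiv), CH2Cl2, 0 → 23 °C
Reagents that add atoms: di-tert-butyl dicarbonate, CC(C)(C)OC(=O)OC(=O)OC(C)(C)C
Why: DMAP-catalysed acyl transfer turns the primary allylic alcohol into a tert-butyl carbonate, which serves as protecting group now and as the ionisable leaving group in step 12.

Step 3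
Reactants: 3 (2E,6E)-8-[(tert-butoxycarbonyl)oxy]-3,7-dimethylocta-2,6-dien-1-yl acetate
Product: 4 tert-butyl (2E,6E)-8-hydroxy-2,6-dimethylocta-2,6-dien-1-yl carbonate
Conditions: K2CO3 (0.2 equiv), MeOH, 0 °C
Reagents that add atoms: none
Why: Base-catalysed transesterification (Zemplén-type methanolysis) removes the unhindered acetate much faster than methoxide attacks the hindered, less electrophilic tert-butyl carbonate.

Step 4
Reactants: 4 tert-butyl (2E,6E)-8-hydroxy-2,6-dimethylocta-2,6-dien-1-yl carbonate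
Product: 5 tert-butyl (2E,6E)-2,6-dimethyl-8-oxoocta-2,6-dien-1-yl carbonate
Conditions: MnO2 (15 equiv), CH2Cl2, 23 °C
Reagents that add atoms: none
Why: MnO2 allylic oxidation gives the (E)-enal without E/Z erosion, as for geraniol to geranial, and does not touch the carbonate.

Step 5
Reactants: 6 (4R)-4-benzyl-3-propanoyl-1,3-oxazolidin-2-one; 7 allyl iodide
Product: 8 (4R)-4-benzyl-3-[(2S)-2-methylpent-4-enoyl]-1,3-oxazolidin-2-one
Conditions: NaN(SiMe3)2, THF, −78 °C; then 7, −78 → −45 °C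
Reagents that add atoms: none
Why: Evans asymmetric alkylation: the chelated Z sodium enolate is allylated on the face opposite the benzyl group, which sets the future C10′ as 2S (dr typically ≥ 97:3).

Step 6
Reactants: 8 (4R)-4-benzyl-3-[(2S)-2-methylpent-4-enoyl]-1,3-oxazolidin-2-one
Product: 9 (2S)-2-methylpent-4-en-1-ol
Conditions: LiBH4, H2O (1 equiv), Et2O, 0 °C
Reagents that add atoms: none
Why: Reductive cleavage of the exocyclic imide carbonyl with LiBH4 gives the primary alcohol without epimerisation and returns the auxiliary.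

Step 7
Reactants: 9 (2S)-2-methylpent-4-en-1-ol
Product: 10 5-{[(2S)-2-methylpent-4-en-1-yl]sulfanyl}-1-phenyl-1H-tetrazole
Conditions: 1-phenyl-1H-tetrazole-5-thiol, PPh3, DIAD, THF, 0 → 23 °C
Reagents that add atoms: 1-phenyl-1H-tetrazole-5-thiol, Sc1nnnn1-c1ccccc1
Why: Mitsunobu thioetherification is an SN2 displacement at the primary carbon, so the adjacent stereocentre is untouched.

Step 8
Reactants: 10 5-{[(2S)-2-methylpent-4-en-1-yl]sulfanyl}-1-phenyl-1H-tetrazole
Product: 11 5-{[(2S)-2-methylpent-4-en-1-yl]sulfonyl}-1-phenyl-1H-tetrazole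
Conditions: (NH4)6Mo7O24·4H2O (10 mol%), 30% aq. H2O2, EtOH, 0 → 23 °C
Reagents that add atoms: hydrogen peroxide, OO
Why: Molybdate-catalysed peroxide oxidation takes the sulfide to the sulfone while the unactivated terminal alkene is inert; it is done before the oxidation-sensitive furan is introduced.

Step 9
Reactants: 11 5-{[(2S)-2-methylpent-4-en-1-yl]sulfonyl}-1-phenyl-1H-tetrazole; 12 3-bromofuran
Product: 14 5-{[(2S)-5-(furan-3-yl)-2-methylpentyl]sulfonyl}-1-phenyl-1H-tetrazole, via B-alkyl-9-BBN borane 13 (not isolated)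
Conditions: 9-BBN-H, THF, 0 → 23 °C; then 12, PdCl2(dppf) (5 mol%), AsPh3 (5 mol%), Cs2CO3, DMF/H2O, 23 °C
Reagents that add atoms: 9-borabicyclo[3.3.1]nonane, B1C2CCCC1CCC2 (its atoms are carried only in 13)
Why: Anti-Markovnikov hydroboration followed by B-alkyl Suzuki–Miyaura coupling joins the terminal carbon to C3 of the furan under a carbonate base mild enough for the tetrazolyl sulfone; the stereocentre is remote from both reacting centres.

Step 10
Reactants: 5 tert-butyl (2E,6E)-2,6-dimethyl-8-oxoocta-2,6-dien-1-yl carbonate; 14 5-{[(2S)-5-(furan-3-yl)-2-methylpentyl]sulfonyl}-1-phenyl-1H-tetrazole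
Product: 15 tert-butyl (2E,6E,8E,10S)-13-(furan-3-yl)-2,6,10-trimethyltrideca-2,6,8-trien-1-yl carbonate
Conditions: 14, KN(SiMe3)2, DME, −60 °C; then 5, −60 → 23 °C
Reagents that add atoms: none
Why: Julia–Kocienski olefination (addition, Smiles rearrangement, loss of SO2 and tetrazololate); pairing an alkyl tetrazolyl sulfone with a conjugated aldehyde is the E-selective combination, and the stereocentre β to the carbanion cannot epimerise.

Step 11
Reactants: 16 3-methyltetronic acid [4-hydroxy-3-methylfuran-2(5H)-one]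
Product: 18 3-methyl-4-[(triisopropylsilyl)oxy]-2-[(trimethylsilyl)oxy]furan, via silyl butenolide 17 (not isolated)
Conditions: i-Pr3SiOTf (1.0 equiv), Et3N (2.5 equiv), CH2Cl2, 0 °C; then Me3SiOTf (1.1 equiv), 0 → 23 °C; pentane extraction under argon, used crude
Reagents that add atoms: triisopropylsilyl trifluoromethanesulfonate, CC(C)[Si](C(C)C)(C(C)C)OS(=O)(=O)C(F)(F)F; trimethylsilyl trifluoromethanesulfonate, C[Si](C)(C)OS(=O)(=O)C(F)(F)F
Why: Soft enolisation: the acidic enol OH takes the robust silyl group first, then Me3SiOTf activates the vinylogous-ester carbonyl so that Et3N removes a C5 proton and the aromatic 2-silyloxyfuran forms (standard silyloxyfuran formation from butenolides).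

Step 12
Reactants: 15 tert-butyl (2E,6E,8E,10S)-13-(furan-3-yl)-2,6,10-trimethyltrideca-2,6,8-trien-1-yl carbonate; 18 3-methyl-4-[(triisopropylsilyl)oxy]-2-[(trimethylsilyl)oxy]furan
Product: 20 (5R)-4-hydroxy-3-methyl-5-[(2E,6E,8E,10S)-13-(furan-3-yl)-2,6,10-trimethyltrideca-2,6,8-trien-1-yl]furan-2(5H)-one (CNP0269661.2), via C5-allylated silyl butenolide 19 (not isolated)
Conditions: 18 (1.5 equiv), Pd2(dba)3·CHCl3 (2.5 mol%), DACH-phenyl Trost ligand (7.5 mol%, its enantiomer chosen for 5R), THF, 0 → 23 °C; then 1 M aq. HCl, THF, 0 °C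
Reagents that add atoms: none
Why: Proposed new method: zerovalent palladium ionises the allylic tert-butyl carbonate of 15 with loss of CO2, and the liberated tert-butoxide strips the trimethylsilyl group from 18 to give a furan-2-olate ion-paired with the cationic π-allylpalladium complex; C3 of this furanolate is blocked by its methyl group and flanked by two oxygen-bearing carbons while the 4-silyloxy group raises the electron density at the free C5, so outer-sphere attack from C5 on the unsubstituted allyl terminus (which keeps the 2′E alkene) breaks the furan aromaticity, forms the C5–C1′ bond and sets C5 as R inside the chiral pocket of the ligand; no free base builds up, so the new C5–H is not epimerised, and dilute acid then cleaves the vinylogous silyl ester to the tetronic acid; the closest known reaction types are the Tsuji allylation of silyl enol ethers with allyl carbonates, the palladium-catalysed decarboxylative asymmetric allylic alkylation of furan-2-yl (dienol) carbonates and the C5-selective alkylation of lithiated 4-O-alkyl 3-methyltetronates.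

## Compound list

1 | geranyl acetate [(2E)-3,7-dimethylocta-2,6-dien-1-yl acetate] | CC(C)=CCC/C(C)=C/COC(C)=O | starting material
2 | (2E,6E)-8-hydroxy-3,7-dimethylocta-2,6-dien-1-yl acetate | OC/C(C)=C/CC/C(C)=C/COC(C)=O | intermediate
3 | (2E,6E)-8-[(tert-butoxycarbonyl)oxy]-3,7-dimethylocta-2,6-dien-1-yl acetate | CC(C)(C)OC(=O)OC/C(C)=C/CC/C(C)=C/COC(C)=O | intermediate
4 | tert-butyl (2E,6E)-8-hydroxy-2,6-dimethylocta-2,6-dien-1-yl carbonate | CC(C)(C)OC(=O)OC/C(C)=C/CC/C(C)=C/CO | intermediate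
5 | tert-butyl (2E,6E)-2,6-dimethyl-8-oxoocta-2,6-dien-1-yl carbonate | CC(C)(C)OC(=O)OC/C(C)=C/CC/C(C)=C/C=O | intermediate
6 | (4R)-4-benzyl-3-propanoyl-1,3-oxazolidin-2-one | CCC(=O)N1[C@H](Cc2ccccc2)COC1=O | starting material
7 | allyl iodide (3-iodoprop-1-ene) | C=CCI | starting material
8 | (4R)-4-benzyl-3-[(2S)-2-methylpent-4-enoyl]-1,3-oxazolidin-2-one | C=CC[C@H](C)C(=O)N1[C@H](Cc2ccccc2)COC1=O | intermediate
9 | (2S)-2-methylpent-4-en-1-ol | C=CC[C@H](C)CO | intermediate
10 | 5-{[(2S)-2-methylpent-4-en-1-yl]sulfanyl}-1-phenyl-1H-tetrazole | C=CC[C@H](C)CSc1nnnn1-c1ccccc1 | intermediate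
11 | 5-{[(2S)-2-methylpent-4-en-1-yl]sulfonyl}-1-phenyl-1H-tetrazole | O=S(=O)(C[C@@H](C)CC=C)c1nnnn1-c1ccccc1 | intermediate
12 | 3-bromofuran | Brc1ccoc1 | starting material
13 | 5-({(2S)-5-(9-borabicyclo[3.3.1]nonan-9-yl)-2-methylpentyl}sulfonyl)-1-phenyl-1H-tetrazole | B1(C2CCCC1CCC2)CCC[C@H](C)CS(=O)(=O)c1nnnn1-c1ccccc1 | intermediate
14 | 5-{[(2S)-5-(furan-3-yl)-2-methylpentyl]sulfonyl}-1-phenyl-1H-tetrazole | O=S(=O)(C[C@@H](C)CCCc1ccoc1)c1nnnn1-c1ccccc1 | intermediate
15 | tert-butyl (2E,6E,8E,10S)-13-(furan-3-yl)-2,6,10-trimethyltrideca-2,6,8-trien-1-yl carbonate | CC(C)(C)OC(=O)OC/C(C)=C/CC/C(C)=C/C=C/[C@@H](C)CCCc1ccoc1 | intermediate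
16 | 3-methyltetronic acid [4-hydroxy-3-methylfuran-2(5H)-one] | CC1=C(O)COC1=O | starting material
17 | 3-methyl-4-[(triisopropylsilyl)oxy]furan-2(5H)-one | CC1=C(O[Si](C(C)C)(C(C)C)C(C)C)COC1=O | intermediate
18 | 3-methyl-4-[(triisopropylsilyl)oxy]-2-[(trimethylsilyl)oxy]furan | Cc1c(O[Si](C)(C)C)occ1O[Si](C(C)C)(C(C)C)C(C)C | intermediate
19 | (5R)-5-[(2E,6E,8E,10S)-13-(furan-3-yl)-2,6,10-trimethyltrideca-2,6,8-trien-1-yl]-3-methyl-4-[(triisopropylsilyl)oxy]furan-2(5H)-one | CC1=C(O[Si](C(C)C)(C(C)C)C(C)C)[C@@H](C/C(C)=C/CC/C(C)=C/C=C/[C@@H](C)CCCc2ccoc2)OC1=O | intermediate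
20 | (5R)-4-hydroxy-3-methyl-5-[(2E,6E,8E,10S)-13-(furan-3-yl)-2,6,10-trimethyltrideca-2,6,8-trien-1-yl]furan-2(5H)-one (CNP0269661.2) | CC1=C(O)[C@@H](C/C(C)=C/CC/C(C)=C/C=C/[C@@H](C)CCCc2ccoc2)OC1=O | target

## Step count and risks

Total step count: 12 (steps 1–4 enal, steps 5–9 sulfone, step 10 union, step 11 nucleophile, step 12 key step).
Longest linear sequence: 7 steps (5 → 6 → 7 → 8 → 9 → 10 → 12).

The three steps most likely to fail:

**Step 12** (C3 versus C5 attack of the furanolate, level of enantiocontrol, ionisation of a trisubstituted allyl carbonate). Fallback: the stereocentre is set by auxiliary control on an acyclic glycolate and the lactone ring is built afterwards by Dieckmann cyclisation, instead of alkylating a preformed ring. It sets out from 15 and comes back to the route at 20.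
- NaOMe in MeOH (23 °C) cleaves the carbonate of 15 to (2E,6E,8E,10S)-13-(furan-3-yl)-2,6,10-trimethyltrideca-2,6,8-trien-1-ol F1.
- CBr4/PPh3 (CH2Cl2, 0 °C) gives (2E,6E,8E,10S)-1-bromo-13-(furan-3-yl)-2,6,10-trimethyltrideca-2,6,8-triene F2.
- The sodium enolate (NaN(SiMe3)2, THF, −78 °C) of the glycolate imide (4S)-4-benzyl-3-{[(4-methoxybenzyl)oxy]acetyl}-1,3-oxazolidin-2-one (COc1ccc(COCC(=O)N2[C@@H](Cc3ccccc3)COC2=O)cc1) is alkylated by F2 on the face opposite the benzyl group to give (4S)-4-benzyl-3-[(2R,4E,8E,10E,12S)-15-(furan-3-yl)-2-[(4-methoxybenzyl)oxy]-4,8,12-trimethylpentadeca-4,8,10-trienoyl]-1,3-oxazolidin-2-one F3.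
- NaOMe in MeOH/THF (−20 °C) gives methyl (2R,4E,8E,10E,12S)-15-(furan-3-yl)-2-[(4-methoxybenzyl)oxy]-4,8,12-trimethylpentadeca-4,8,10-trienoate F4.
- DDQ (CH2Cl2/pH 7 buffer, 0 °C) removes the 4-methoxybenzyl group to give methyl (2R,4E,8E,10E,12S)-15-(furan-3-yl)-2-hydroxy-4,8,12-trimethylpentadeca-4,8,10-trienoate F5.
- Propanoyl chloride/pyridine gives methyl (2R,4E,8E,10E,12S)-15-(furan-3-yl)-4,8,12-trimethyl-2-(propanoyloxy)pentadeca-4,8,10-trienoate F6.
- LiN(SiMe3)2 (THF, −78 → 0 °C) closes the ring by Dieckmann condensation with loss of methanol and gives 20 directly.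

**Step 10** (E/Z ratio at the new C8′=C9′ alkene, base-sensitive enal and carbonate). Fallback: the C8′–C9′ bond is made as a single bond by sulfone alkylation and the alkene is formed by elimination, instead of by olefination. It sets out from 4 (together with 14) and comes back at 15.
- CBr4/PPh3 (CH2Cl2, 0 °C) converts 4 into tert-butyl (2E,6E)-8-bromo-2,6-dimethylocta-2,6-dien-1-yl carbonate F7.
- The potassium anion of 14 (KN(SiMe3)2, THF, −78 °C) is alkylated by F7 to tert-butyl (2E,6E,10S)-13-(furan-3-yl)-2,6,10-trimethyl-9-[(1-phenyl-1H-tetrazol-5-yl)sulfonyl]trideca-2,6-dien-1-yl carbonate F8 (both C9 epimers).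
- DBU (toluene, 60 °C) eliminates the sulfinate towards the more acidic allylic hydrogens and gives the conjugated (6E,8E)-diene 15.

**Step 9** (tetrazolyl sulfone under aqueous basic coupling conditions). Fallback: the furan is coupled on before the base-labile sulfone exists, and the sulfone is generated last. It sets out from 10 and comes back at 14.
- Hydroboration of sulfide 10 with 9-BBN-H (THF, 23 °C) gives 5-({(2S)-5-(9-borabicyclo[3.3.1]nonan-9-yl)-2-methylpentyl}sulfanyl)-1-phenyl-1H-tetrazole F9.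
- F9 is coupled in the same flask with 12 (PdCl2(dppf), K3PO4, DMF/H2O, 50 °C) to give 5-{[(2S)-5-(furan-3-yl)-2-methylpentyl]sulfanyl}-1-phenyl-1H-tetrazole F10.
- Oxidation with (NH4)6Mo7O24·4H2O/H2O2 (EtOH, 0 °C, stopped as soon as the sulfoxide is consumed) gives 14.

## Further compounds

F1 | step 12 | (2E,6E,8E,10S)-13-(furan-3-yl)-2,6,10-trimethyltrideca-2,6,8-trien-1-ol | OC/C(C)=C/CC/C(C)=C/C=C/[C@@H](C)CCCc1ccoc1
F2 | step 12 | (2E,6E,8E,10S)-1-bromo-13-(furan-3-yl)-2,6,10-trimethyltrideca-2,6,8-triene | BrC/C(C)=C/CC/C(C)=C/C=C/[C@@H](C)CCCc1ccoc1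
F3 | step 12 | (4S)-4-benzyl-3-[(2R,4E,8E,10E,12S)-15-(furan-3-yl)-2-[(4-methoxybenzyl)oxy]-4,8,12-trimethylpentadeca-4,8,10-trienoyl]-1,3-oxazolidin-2-one | COc1ccc(CO[C@H](C/C(C)=C/CC/C(C)=C/C=C/[C@@H](C)CCCc2ccoc2)C(=O)N2[C@@H](Cc3ccccc3)COC2=O)cc1
F4 | step 12 | methyl (2R,4E,8E,10E,12S)-15-(furan-3-yl)-2-[(4-methoxybenzyl)oxy]-4,8,12-trimethylpentadeca-4,8,10-trienoate | COc1ccc(CO[C@H](C/C(C)=C/CC/C(C)=C/C=C/[C@@H](C)CCCc2ccoc2)C(=O)OC)cc1
F5 | step 12 | methyl (2R,4E,8E,10E,12S)-15-(furan-3-yl)-2-hydroxy-4,8,12-trimethylpentadeca-4,8,10-trienoate | O[C@H](C/C(C)=C/CC/C(C)=C/C=C/[C@@H](C)CCCc1ccoc1)C(=O)OC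
F6 | step 12 | methyl (2R,4E,8E,10E,12S)-15-(furan-3-yl)-4,8,12-trimethyl-2-(propanoyloxy)pentadeca-4,8,10-trienoate | CCC(=O)O[C@H](C/C(C)=C/CC/C(C)=C/C=C/[C@@H](C)CCCc1ccoc1)C(=O)OC
F7 | step 10 | tert-butyl (2E,6E)-8-bromo-2,6-dimethylocta-2,6-dien-1-yl carbonate | CC(C)(C)OC(=O)OC/C(C)=C/CC/C(C)=C/CBr
F8 | step 10 | tert-butyl (2E,6E,10S)-13-(furan-3-yl)-2,6,10-trimethyl-9-[(1-phenyl-1H-tetrazol-5-yl)sulfonyl]trideca-2,6-dien-1-yl carbonate | CC(C)(C)OC(=O)OC/C(C)=C/CC/C(C)=C/CC([C@@H](C)CCCc1ccoc1)S(=O)(=O)c1nnnn1-c1ccccc1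
F9 | step 9 | 5-({(2S)-5-(9-borabicyclo[3.3.1]nonan-9-yl)-2-methylpentyl}sulfanyl)-1-phenyl-1H-tetrazole | B1(C2CCCC1CCC2)CCC[C@H](C)CSc1nnnn1-c1ccccc1
F10 | step 9 | 5-{[(2S)-5-(furan-3-yl)-2-methylpentyl]sulfanyl}-1-phenyl-1H-tetrazole | c1cc(CCC[C@H](C)CSc2nnnn2-c2ccccc2)co1
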